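The easy step here is the making of target: in the south flask substrate and reagent give it with a forward half-life of 0.067 h, and what needs counting is the slow leak around that step.

    substrate + reagent ⇌ target (K1 = 210 L mol⁻¹, k1 = 0.017 L mol⁻¹ s⁻¹)
    substrate ⇌ intermediate A (K2 = 0.46, k2 = 6.2 × 10⁻⁵ s⁻¹)
    intermediate A ⇌ intermediate B (K3 = 0.35, k3 = 6.7 × 10⁻⁵ s⁻¹)
    intermediate A ⇌ intermediate C (K4 = 1.2, k4 = 8.7 × 10⁻⁴ s⁻¹)
    reagent + intermediate C → side product (k5 = 5.3 × 10⁻⁴ L mol⁻¹ s⁻¹)

| setting | south-west | north | south | north-west |
|---|---|---|---|---|
| substrate | 0.21 M | 0.21 M | 0.21 M | 0.21 M |
| reagent | 0.800 equiv | 0.800 equiv (fed, over 7.50 h) | 0.800 equiv | 0.800 equiv |
| remark | one stirred flow tank at steady state, fed with the mixture as stated, mean residence time 15 h | a stirred flask in which reagent is dosed at a steady rate over 7.50 h without added volume, worked up at 15 h | everything together in a closed stirred flask, run for 15 h | plug flow through a tube for 15 h, no back-mixing |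
| time |  | 15 h | 15 h | 15 h |

- the stated concentrations are those of everything mixed, before any reaction; amounts are the same in each set-up
- the feed brings no volume worth counting
- run time (north): 15 h

* the set-up with the highest share of target in all that became target or side product, at the outlet or at the end ("none" if the first two lie within 2 percentage points) (south-west / north / south / north-west / none)
* share of target in all that became target or side product, at the outlet or at the end, south-west
* share of target in all that became target or side product, at the outlet or at the end, north
* share of target in all that became target or side product, at the outlet or at the end, south
* share of target in all that became target or side product, at the outlet or at the end, north-west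

Two times carry the reckoning for the closed flask. The target step relaxes far faster than the run of 15 h, and the step between intermediate A and intermediate C does so too, at 0.121 h, so both are taken at their balance. Target then stands at its equilibrium constant times substrate times reagent; it is the resting state of the material, since that constant times starting substrate is 44. Once filled, intermediate C stands to substrate as the product of the two equilibrium constants on the way there, 0.552.

Side product forms at its rate constant times reagent times intermediate C. Divided by target, reagent and substrate cancel, and what stays is the leak time of target, 199 h: the time in which, while these balances hold, side product equal to the standing target is made. It is 210 L mol⁻¹ over the product of 5.3 × 10⁻⁴ L mol⁻¹ s⁻¹, 0.46 and 1.2.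

The other time is how long the leak has been open. The isomers start empty. Intermediate A and intermediate C, held at their balance, form a pool that fills from substrate by the forward constant of step 2 and drains back through intermediate A, so with substrate taken as steady and intermediate B left aside its mean fill time is 2.25 h, shorter than the run, and the south flask has an open time of 12.7 h. Their ratio counts turnovers of target through the exit, 0.0639, which is the expected side product over target, and the share of target comes to 94.0%. A tube without back-mixing repeats the closed flask, so north-west ties with south, and that tie points to none; the tank and the dosed flask run on other clocks and are not reckoned here.

The forecast, holding that “batch and plug flow are identical”, gave 94.8% for south-west, 94.2% for north, 94.9% for south, 94.9% for north-west, and none as best. The simulation gives 94.2%, 92.0%, 95.0% and 95.0% in that order, and none as best.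

In the south flask the target step relaxes with a half-life of 0.199 h at the asked time, far shorter than the run, and side product over target reads 0.0532 beside the counted 0.0639. Read at 2.5 d, the same flask has an open time of 57.7 h, so the leak time counts 0.290 turnovers and a share of 77.5%. The computed share there is 77.9%.

The numbers of this flask are those of an exercise; what happens was integrated by code.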